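All runs were generated by integration with constants of no real substance; scatter was added.

You read one flask at 30 h and its twin, with the same charge, at 50 h, so the question is what the extra 20.0 h does to the excess of right-handed over left-handed substrate.

all flasks: gas 4.4 mM (held); precatalyst 40 µM

|  | left-handed substrate | right-handed substrate | remark | time |
|---|---|---|---|---|
| violet | 10 mM | 10 mM | run made earlier |  |
| green | 15 mM | 15 mM | run made earlier |  |
| Wednesday's | 20 mM | 20 mM |  | 30 h |
| Sunday's | 20 mM | 20 mM |  | 50 h |

| run | time / h | right-handed substrate / % | left-handed substrate / % | left-handed product / % |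
|---|---|---|---|---|
| violet | 2.00 | 52.1 | 50.3 | 0.7 |
| violet | 3.00 | 48.3 | 49.9 | 0 |
| violet | 5.00 | 50.2 | 49.5 | 0 |
| violet | 8.00 | 48.7 | 49.2 | 0.2 |
| violet | 15.0 | 48.4 | 44.1 | 5.8 |
| violet | 25.0 | 44.2 | 35.2 | 10.8 |
| green | 1.50 | 48.1 | 51.5 | 0 |
| green | 5.00 | 51.5 | 49.4 | 0.1 |
| green | 8.00 | 48.6 | 46.9 | 1.9 |
| green | 12.0 | 47.8 | 45.3 | 3.9 |
| green | 20.0 | 47.6 | 39.9 | 9.9 |
| green | 25.0 | 45.5 | 37.6 | 12.4 |

(readings scatter by 1 percentage point)

1. the flask that ends with the higher excess of right-handed substrate over left-handed substrate among what is left of the two, or "neither" when 2 percentage points or less lies between them (Wednesday's / Sunday's / neither)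
2. excess of right-handed substrate over left-handed substrate among what is left of the two at the end, Wednesday's
3. excess of right-handed substrate over left-handed substrate among what is left of the two at the end, Sunday's

- catalyst is single-handed; left-handed substrate and right-handed substrate are mirror images of each other, charged as a racemate, each of them at the stated concentration
- at the start none of the gas is in solution
- an excess is the difference of the two amounts in percent of their sum
- an excess is below zero if the other one leads

Call the depth of a hand minus ln of the fraction of its own charge still left. If both hands are first order in themselves on one catalyst, the catalyst's history cancels in the ratio of their depths. At 25.0 h the violet run gives a ratio of 2.85 and the green run 3.02, so take 2.93: this reading, the selectivity factor s, left-handed depth over right-handed depth, is what you carry.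

Now I draw the curve, treating the loadings as one. The excess starts with no slope that the scatter lets you see: at 8.00 h the violet run still reads 48.7% against 49.2%. I put the knee at that time. By 25.0 h the left-handed depth averages 0.318, a straight climb of 0.0187 h⁻¹. On that line the left-handed fraction crosses half near 45.1 h. At 30 h, Wednesday's left-handed fraction is 66.3% and the right-handed one 86.9%, an excess of 13.5%. At 50 h, Sunday's are 45.6% and 76.5%, an excess of 25.3%. By this rule the curve's level is full excess, 100 per cent, reached as the left-handed fraction goes to nothing.

The forecast named Sunday's, with 13% and 23%, the second below mine, on the ground that “After induction, the left-handed substrate decays roughly first order”.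

The simulation gives Sunday's: 10.5% for Wednesday's and 24.1% for Sunday's.

    reagent + catalyst + left-handed substrate → catalyst + left-handed product (k = 3700 M⁻² min⁻¹)
    reagent + catalyst + right-handed substrate → catalyst + right-handed product (k = 1600 M⁻² min⁻¹)
    gas ⇌ reagent, rate k3*(csat - [reagent]) (kL = 0.0150 min⁻¹)
    precatalyst → catalyst (k = 5.20 × 10⁻⁴ min⁻¹)

The difference in time is the main reason for the gap: Sunday's stands at 24.1%, and with the extra time taken away it stands at 10.5%. Enter Wednesday's left-handed fraction of 69% with s of 2.93: the rule gives an excess of 12.2%, and the flask holds 10.5%. Wednesday's flask, read instead at 72.0 h, keeps a left-handed fraction of 22%, where the rule gives 46.6%, above the 40.9% that flask holds.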